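Follow the partner.

common to all: starting material 0.020 M; free catalyst 1 mol%

| flask | partner | remark | time |
|---|---|---|---|
| blue | 0.950 equiv | a single well-mixed tank run continuously and read at steady state, 12 h in it on average |  |
| amber | 0.950 equiv | a closed flask charged with all of it at once and left for 12 h | 12 h |
| ochre | 0.950 equiv | one stirred flow tank at steady state, fed with the mixture as stated, mean residence time 120 h |  |
| violet | 0.950 equiv (fed, over 9.60 h) | all but partner at the start; partner goes in evenly over 9.60 h, the run ends at 12 h | 12 h |

    partner + free catalyst → catalyst intermediate A (k1 = 2900 M⁻¹ h⁻¹)
    catalyst intermediate A → released group + catalyst intermediate B (k2 = 280 h⁻¹)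
    starting material + catalyst intermediate B ⇌ catalyst intermediate C (K3 = 50 M⁻¹, k3 = 2200 M⁻¹ h⁻¹)
    catalyst intermediate C → free catalyst + target (k4 = 16 h⁻¹)
    partner → decomposed reagent (k5 = 0.98 h⁻¹)

- the stated concentrations are those of everything mixed, before any reaction; amounts are the same in each set-up
- the feed brings no volume worth counting
- run time (amber): 12 h

1. the set-up with the highest amount of target at the outlet or at the end, in percent of the starting material put in ("none" if the first two lie within 2 percentage points) (blue / amber / ochre / violet / none)
2. amount of target at the outlet or at the end, in percent of the starting material put in, blue
3. amount of target at the outlet or at the end, in percent of the starting material put in, amber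
4. amount of target at the outlet or at the end, in percent of the starting material put in, ochre
5. amount of target at the outlet or at the end, in percent of the starting material put in, violet

At the low end of [partner], with the catalyst 2.00 × 10⁻⁴ M all free, partner has two exits. It binds at 0.580 h⁻¹ and decays at 0.98 h⁻¹, so binding loses, at odds of 0.592. At the high end the catalyst is busy: a trip round the cycle takes 0.151 h at the charged [starting material].

Adding the wait for partner to that trip joins the ends and gives the half-load level 0.00228 M, the [partner] at which the catalyst waits as long as it works. At any [partner], the share of partner that reaches the catalyst is the odds divided by (one + odds + [partner]/level).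

Amber sweeps [partner] down from 0.0190 M. Summing the share over that sweep gives odds × level × ln(one + charge/((one + odds) × level)), which is 12.3% of the starting material.

The other three hold a level where supply, the charge spread over the stated time, equals the partner's losses. I neglect what flows out, and I apply the held share to the whole charge. Blue holds 0.00116 M, which gives 26.8%. Ochre holds 1.03 × 10⁻⁴ M, which gives 34.3%. Violet holds 0.00149 M, which gives 25.1%. My pick is ochre.

The forecast also picks ochre, with 24.3% for blue, 12.4% for amber, 33.9% for ochre and 24.5% for violet, on the ground that a low [partner] “favours the catalyst”. For blue, my figure stands above the forecast's.

The simulation gives ochre as best, with 24.2% for blue, 12.6% for amber, 33.8% for ochre and 25.1% for violet.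

Take a neighbour of amber charged with 0.240 equiv of partner, so 0.00480 M. The same sweep with the same half-load level gives 5.68%. That flask ends with partner, the limiting reagent, at 0%. From a quarter of amber's partner it makes about half of amber's target, 5.86%.

All constants belong to no real substance.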